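**Plan**
- Retrosynthesis first cuts the two ester bonds (O1–acyl, O7–coumaroyl) and the cinnamate C=C. The dihydropyran is then opened at C1–O2 and C3–C4: its C3=C4 enol ether sits between C4 (α-carbon of an acetic ester arm on C5) and the C1 aldehyde carbon on C9, so C3 and O2 can come from one formate unit.
- The cyclopentane is cut at C4–C5 (conjugate addition of an acetate enolate to a C9 enal), at C5=C9 (ring-closing metathesis) and at C8–C9 (addition of a 2-metallated acrolein acetal to a C8 ketone).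
- Forward: 2-deoxy-D-ribose gives the open-chain C5–C10 ketone; the C8–C9 bond is made, then the carbocycle (first ring), then the C4/C11 arm; formylation and lactol closure give the dihydropyran (second ring); ester reduction, the O7 and O1 acylations and desilylation finish.
- Stereochemistry: C7 is C3 of the sugar; C8 comes from chelation-controlled addition; C5 from attack anti to the C7 and C8 carbon/ether substituents; C9 from protonation and, if needed, equilibration to the cis-fused bicycle; C1 from the anomeric preference of the lactol.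
- The Z alkene comes from an Ando-type olefination and the (R)-3-methylpentanoyl group from the purchased acid.

Key step: step 12

Remark: atoms carry iridoid numbers (C1 acetal carbon, O2, C3=C4, C5/C9 ring fusion, C6–C8 cyclopentane, C10 on C8, C11 on C4); PMB = 4-methoxybenzyl, TIPS = triisopropylsilyl, TES = triethylsilyl, TBS = tert-butyldimethylsilyl; (R)-3-methylpentanoic acid and (diphenoxyphosphoryl)acetic acid are assumed to be purchasable.

**Step 1**
Reactants: 1 2-deoxy-D-ribose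
Product: 2 (2R,3S)-hex-5-ene-1,2,3-triol
Conditions: Ph3PCH3Br, KOtBu, THF, 0 °C → rt
Reagents that add atoms: methyltriphenylphosphonium bromide, C[P+](c1ccccc1)(c1ccccc1)c1ccccc1.[Br-]
Why: Wittig methylenation of the open-chain aldehyde tautomer turns the aldehyde carbon (the future C5) into a vinyl CH, and neither carbinol centre is touched.

**Step 2**
Reactants: 2 (2R,3S)-hex-5-ene-1,2,3-triol
Product: 3 (2R,4S,5R)-2-(4-methoxyphenyl)-4-(prop-2-en-1-yl)-1,3-dioxan-5-ol
Conditions: 4-MeOC6H4CH(OMe)2, camphorsulfonic acid (cat.), CH2Cl2, rt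
Reagents that add atoms: 4-methoxybenzaldehyde dimethyl acetal, COc1ccc(C(OC)OC)cc1
Why: Acid-catalysed transacetalisation under equilibrating conditions should favour the six-membered 1,3-dioxane across O10 and O7 with aryl, allyl and hydroxyl all equatorial, which fixes the acetal carbon as 2R and leaves only the C8 hydroxyl free.

**Step 3**
Reactants: 3 (2R,4S,5R)-2-(4-methoxyphenyl)-4-(prop-2-en-1-yl)-1,3-dioxan-5-ol
Product: 4 (2R,3S)-3-(PMBO)hex-5-ene-1,2-diol
Conditions: (iBu)2AlH, CH2Cl2, −78 → 0 °C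
Reagents that add atoms: none
Why: Regioselective reductive opening of the 4-methoxybenzylidene acetal, in which the aluminium hydride binds the less hindered primary oxygen and hydride goes to the acetal carbon, should leave the PMB ether on the secondary O7.

**Step 4**
Reactants: 4 (2R,3S)-3-(PMBO)hex-5-ene-1,2-diol
Product: 5 (2R,3S)-3-(PMBO)-1-(TIPSO)hex-5-en-2-ol
Conditions: TIPSCl, imidazole, CH2Cl2, 0 °C → rt
Reagents that add atoms: triisopropylsilyl chloride, CC(C)[Si](Cl)(C(C)C)C(C)C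
Why: Silyl ether formation with the bulky chloride is selective for the primary O10 hydroxyl, and the TIPS ether will not chelate magnesium in step 6.

**Step 5**
Reactants: 5 (2R,3S)-3-(PMBO)-1-(TIPSO)hex-5-en-2-ol
Product: 6 (3S)-3-(PMBO)-1-(TIPSO)hex-5-en-2-one
Conditions: Dess–Martin periodinane, CH2Cl2, 0 °C → rt
Reagents that add atoms: none
Why: Dess–Martin oxidation converts the C8 carbinol into the ketone under near-neutral conditions that should not epimerise the α-alkoxy centre C7.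

**Step 6**
Reactants: 6 (3S)-3-(PMBO)-1-(TIPSO)hex-5-en-2-one; 7 2-bromo-3,3-diethoxyprop-1-ene
Product: 8 (3R,4S)-2-(diethoxymethyl)-4-(PMBO)-3-(TIPSOCH2)hepta-1,6-dien-3-ol
Conditions: 7, t-BuLi (2 equiv per Br), Et2O, −78 °C; MgBr2·OEt2, −78 → −40 °C; then 6 premixed with MgBr2·OEt2 in CH2Cl2, −78 °C
Reagents that add atoms: none
Why: Chelation-controlled (Cram chelate) Grignard addition, in which magnesium bridges the ketone oxygen and the PMB ether oxygen on C7 while the TIPS ether stays out, should bring the alkenyl nucleophile (from bromine–lithium exchange and transmetalation) onto the face of the C7 hydrogen and so set C8 as R, with C10 syn and O8 anti to O7 in the later ring.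

**Step 7**
Reactants: 8 (3R,4S)-2-(diethoxymethyl)-4-(PMBO)-3-(TIPSOCH2)hepta-1,6-dien-3-ol
Product: 9 (1R,5S)-2-(diethoxymethyl)-5-(PMBO)-1-(TIPSOCH2)cyclopent-2-en-1-ol
Conditions: second-generation Grubbs catalyst RuCl2(=CHPh)(PCy3)(H2IMes) (5 mol %), CH2Cl2, 40 °C
Reagents that add atoms: none
Why: Ring-closing metathesis between the allyl alkene and the 1,1-disubstituted alkene closes the five-membered ring as the trisubstituted C5=C9 alkene with loss of ethene, helped by the free allylic hydroxyl, and creates no stereocentre.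

**Step 8**
Reactants: 9 (1R,5S)-2-(diethoxymethyl)-5-(PMBO)-1-(TIPSOCH2)cyclopent-2-en-1-ol
Product: 10 (4S,5R)-5-hydroxy-4-(PMBO)-5-(TIPSOCH2)cyclopent-1-ene-1-carbaldehyde
Conditions: pyridinium p-toluenesulfonate (cat.), acetone/H2O (10:1), rt
Reagents that add atoms: water, O
Why: Mild acid hydrolysis of the allylic diethyl acetal, which ionises far more readily than the silyl and benzyl ethers, releases the conjugated C1 aldehyde; it precedes silylation because silyl triflates attack acetals.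

**Step 9**
Reactants: 10 (4S,5R)-5-hydroxy-4-(PMBO)-5-(TIPSOCH2)cyclopent-1-ene-1-carbaldehyde
Product: 11 (4S,5R)-4-(PMBO)-5-(TESO)-5-(TIPSOCH2)cyclopent-1-ene-1-carbaldehyde
Conditions: TESOTf, 2,6-lutidine, CH2Cl2, −78 → 0 °C
Reagents that add atoms: triethylsilyl trifluoromethanesulfonate, CC[Si](CC)(CC)OS(=O)(=O)C(F)(F)F
Why: Silylation of the hindered tertiary O8 hydroxyl with the silyl triflate and a hindered pyridine base blocks later lactonisation onto the C11 ester and should leave the enal untouched at low temperature.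

**Step 10**
Reactants: 11 (4S,5R)-4-(PMBO)-5-(TESO)-5-(TIPSOCH2)cyclopent-1-ene-1-carbaldehyde; 12 methyl acetate
Product: 13 methyl 2-[(1R,2S,3R,4S)-2-formyl-4-(PMBO)-3-(TESO)-3-(TIPSOCH2)cyclopentyl]acetate
Conditions: Al(O-2,6-Ph2C6H3)3 (from Al(CH3)3 and 3 equiv 2,6-diphenylphenol, toluene, rt), 11, −78 °C; then LiOC(OMe)=CH2 (from 12, LiN(iPr)2, THF, −78 °C); 1 M aq. HCl, −78 → 0 °C
Reagents that add atoms: none
Why: Michael addition of the lithium enolate of methyl acetate to the enal held as its complex with aluminium tris(2,6-diphenylphenoxide), which screens the carbonyl carbon and sends the enolate to C5; the enolate should approach anti to the CH2OTIPS group on C8 and the PMB ether on C7 (setting C5), and protonation of the aluminium enolate from the face away from the new side chain should place the formyl group cis to it at C9.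

**Step 11**
Reactants: 13 methyl 2-[(1R,2S,3R,4S)-2-formyl-4-(PMBO)-3-(TESO)-3-(TIPSOCH2)cyclopentyl]acetate
Product: 14 methyl 2-[(1R,2S,3R,4S)-2-(dimethoxymethyl)-4-(PMBO)-3-(TESO)-3-(TIPSOCH2)cyclopentyl]acetate
Conditions: HC(OMe)3, CeCl3·7H2O (cat.), MeOH, 0 °C → rt
Reagents that add atoms: trimethyl orthoformate, COC(OC)OC; methanol, CO
Why: Cerium-catalysed acetalisation with trimethyl orthoformate masks the aldehyde as its dimethyl acetal under conditions mild enough not to epimerise C9 or cleave the silyl ethers, so that only the ester is enolisable in step 12.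

**Step 12**
Reactants: 14 methyl 2-[(1R,2S,3R,4S)-2-(dimethoxymethyl)-4-(PMBO)-3-(TESO)-3-(TIPSOCH2)cyclopentyl]acetate; 15 methyl formate
Product: 18 lactol ester: methyl (1R,4aS,6S,7R,7aS)-1-hydroxy-6-(PMBO)-7-(TESO)-7-(TIPSOCH2)-1,4a,5,6,7,7a-hexahydrocyclopenta[c]pyran-4-carboxylate, via hydroxymethylene ester acetal 16 (not isolated), via hydroxymethylene ester aldehyde 17 (not isolated)
Conditions: LiN(iPr)2 (2.5 equiv), THF, −78 °C; HCO2Me (excess), −78 → 0 °C; then 1 M aq. HCl, THF, 0 °C → rt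
Reagents that add atoms: water, O
Why: LiN(iPr)2 removes a C4 proton, the only acidic C–H once C1 is an acetal, and the ester enolate attacks methyl formate in a crossed Claisen condensation that forms C3–C4 and rests as the stabilised hydroxymethylene enolate. Aqueous acid then hydrolyses the dimethyl acetal, and the enol oxygen on C3 adds to the freed C1 aldehyde in a 6-exo-trig hemiacetalisation that forms C1–O2 and closes the dihydropyran. This follows the familiar pattern in which an ester is formylated under Claisen conditions and the hydroxymethylene ester is trapped as a cyclic hemiacetal, giving a dihydropyran with a β-alkoxyacrylate unit. C1 is the only new stereocentre and is set thermodynamically, because the lactol epimerises through its open form and should settle with the hydroxyl pseudo-axial on the face of H9 (anomeric effect, and away from the substituted C8). The closure needs the C1 and C4 arms cis on the cyclopentane, which steps 10 and 11 provide, and a C9 epimer can still cross over through the enol of the C1 aldehyde because only the cis isomer is drained off as the bicyclic lactol. Chemoselectivity rests on the acetal, which keeps the aldehyde away from the base, and on the vinylogous carbonate, which makes the enol ether tolerant of the acid.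

**Step 13**
Reactants: 18 lactol ester
Product: 19 methyl (1S,4aS,6S,7R,7aS)-6-(PMBO)-1,7-bis(TESO)-7-(TIPSOCH2)-1,4a,5,6,7,7a-hexahydrocyclopenta[c]pyran-4-carboxylate
Conditions: TESCl, imidazole, DMF, 0 °C
Reagents that add atoms: chlorotriethylsilane, CC[Si](Cl)(CC)CC
Why: Silylation of the lactol hydroxyl with retention of its β position (1R becomes 1S by priority change only) protects C1 as a silyl acetal that withstands hydride reduction and is later the most labile silyl ether in the molecule.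

**Step 14**
Reactants: 19 C1 silyl acetal ester
Product: 20 methyl (1S,4aS,6S,7R,7aS)-6-hydroxy-1,7-bis(TESO)-7-(TIPSOCH2)-1,4a,5,6,7,7a-hexahydrocyclopenta[c]pyran-4-carboxylate
Conditions: DDQ, CH2Cl2/pH 7 phosphate buffer (10:1), 0 °C
Reagents that add atoms: none
Why: Oxidative cleavage of the PMB ether with DDQ frees O7 at the stage where the enol ether is deactivated by the ester and should therefore be safe from the oxidant.

**Step 15**
Reactants: 20 C7 alcohol ester
Product: 21 (1S,4aS,6S,7R,7aS)-4-(hydroxymethyl)-1,7-bis(TESO)-7-(TIPSOCH2)-1,4a,5,6,7,7a-hexahydrocyclopenta[c]pyran-6-ol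
Conditions: (iBu)2AlH (4 equiv), CH2Cl2, −78 °C
Reagents that add atoms: none
Why: Hydride reduction of the β-alkoxyacrylate ester at low temperature gives the C11 allylic alcohol by 1,2-reduction while the silyl acetal keeps the latent C1 aldehyde out of reach.

**Step 16**
Reactants: 21 diol
Product: 22 (1S,4aS,6S,7R,7aS)-4-(TBSOCH2)-1,7-bis(TESO)-7-(TIPSOCH2)-1,4a,5,6,7,7a-hexahydrocyclopenta[c]pyran-6-ol
Conditions: TBSCl, imidazole, CH2Cl2, 0 °C
Reagents that add atoms: tert-butyldimethylsilyl chloride, CC(C)(C)[Si](C)(C)Cl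
Why: Silyl ether formation is selective for the primary allylic O11 hydroxyl over the secondary O7 hydroxyl, which is flanked by the quaternary C8.

**Step 17**
Reactants: 22 C7 alcohol; 23 (diphenoxyphosphoryl)acetic acid
Product: 24 (1S,4aS,6S,7R,7aS)-4-(TBSOCH2)-1,7-bis(TESO)-7-(TIPSOCH2)-1,4a,5,6,7,7a-hexahydrocyclopenta[c]pyran-6-yl 2-(diphenoxyphosphoryl)acetate
Conditions: 23, EDC·HCl, DMAP, CH2Cl2, 0 °C → rt
Reagents that add atoms: none
Why: Steglich esterification of the only free hydroxyl, O7, with the phosphonoacetic acid, which acylates hindered alcohols well because the activated acid can react through its ketene.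

**Step 18**
Reactants: 24 phosphonoacetate; 25 4-(TBSO)benzaldehyde
Product: 26 (1S,4aS,6S,7R,7aS)-4-(TBSOCH2)-1,7-bis(TESO)-7-(TIPSOCH2)-1,4a,5,6,7,7a-hexahydrocyclopenta[c]pyran-6-yl (2Z)-3-[4-(TBSO)phenyl]prop-2-enoate
Conditions: NaH, THF, −78 °C; then 25, −78 → −20 °C
Reagents that add atoms: none
Why: Ando-type Horner–Wadsworth–Emmons olefination, in which the diaryl phosphonate collapses fast through the cis oxaphosphetane, should give mainly the (Z)-cinnamate, and the silyl acetal at C1 is inert to the base.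

**Step 19**
Reactants: 26 (Z)-cinnamate silyl acetal; 27 (3R)-3-methylpentanoic acid
Product: 29 (1S,4aS,6S,7R,7aS)-1-{[(3R)-3-methylpentanoyl]oxy}-4-(TBSOCH2)-7-(TESO)-7-(TIPSOCH2)-1,4a,5,6,7,7a-hexahydrocyclopenta[c]pyran-6-yl (2Z)-3-[4-(TBSO)phenyl]prop-2-enoate, via C1 lactol 28 (not isolated)
Conditions: HF·pyridine, pyridine, THF, 0 °C; then 27, EDC·HCl, DMAP, CH2Cl2, −20 → 0 °C
Reagents that add atoms: none
Why: Buffered HF·pyridine should cleave the triethylsilyl acetal ahead of the tertiary TES, primary TBS and TIPS and aryl TBS ethers, and the freed lactol, which rests as the β anomer (hydroxyl trans to the C9–C8 bond), is esterified at once under Steglich conditions with retention, which sets C1 as S.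

**Step 20**
Reactants: 29 fully protected diester
Product: 30 (1S,4aS,6S,7R,7aS)-7-hydroxy-4,7-bis(hydroxymethyl)-1-{[(3R)-3-methylpentanoyl]oxy}-1,4a,5,6,7,7a-hexahydrocyclopenta[c]pyran-6-yl (2Z)-3-(4-hydroxyphenyl)prop-2-enoate (CNP0217341.1)
Conditions: Bu4NF, AcOH (1:1), THF, 0 °C → rt, in the dark
Reagents that add atoms: none
Why: Fluoride desilylation buffered with acetic acid removes the four remaining silyl groups and should avoid base-induced acyl migration from O7 to O10, cleavage of the acyl acetal and Z-to-E isomerisation of the phenolic cinnamate.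

**Compound list**
1 | 2-deoxy-D-ribose | O=CC[C@H](O)[C@H](O)CO | starting material
2 | (2R,3S)-hex-5-ene-1,2,3-triol | C=CC[C@H](O)[C@H](O)CO | intermediate
3 | (2R,4S,5R)-2-(4-methoxyphenyl)-4-(prop-2-en-1-yl)-1,3-dioxan-5-ol | C=CC[C@@H]1O[C@H](c2ccc(OC)cc2)OC[C@H]1O | intermediate
4 | (2R,3S)-3-[(4-methoxybenzyl)oxy]hex-5-ene-1,2-diol | C=CC[C@H](OCc1ccc(OC)cc1)[C@H](O)CO | intermediate
5 | (2R,3S)-3-[(4-methoxybenzyl)oxy]-1-[(triisopropylsilyl)oxy]hex-5-en-2-ol | C=CC[C@H](OCc1ccc(OC)cc1)[C@H](O)CO[Si](C(C)C)(C(C)C)C(C)C | intermediate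
6 | (3S)-3-[(4-methoxybenzyl)oxy]-1-[(triisopropylsilyl)oxy]hex-5-en-2-one | C=CC[C@H](OCc1ccc(OC)cc1)C(=O)CO[Si](C(C)C)(C(C)C)C(C)C | intermediate
7 | 2-bromo-3,3-diethoxyprop-1-ene | C=C(Br)C(OCC)OCC | starting material
8 | (3R,4S)-2-(diethoxymethyl)-4-[(4-methoxybenzyl)oxy]-3-{[(triisopropylsilyl)oxy]methyl}hepta-1,6-dien-3-ol | C=CC[C@H](OCc1ccc(OC)cc1)[C@](O)(CO[Si](C(C)C)(C(C)C)C(C)C)C(=C)C(OCC)OCC | intermediate
9 | (1R,5S)-2-(diethoxymethyl)-5-[(4-methoxybenzyl)oxy]-1-{[(triisopropylsilyl)oxy]methyl}cyclopent-2-en-1-ol | CCOC(OCC)C1=CC[C@H](OCc2ccc(OC)cc2)[C@]1(O)CO[Si](C(C)C)(C(C)C)C(C)C | intermediate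
10 | (4S,5R)-5-hydroxy-4-[(4-methoxybenzyl)oxy]-5-{[(triisopropylsilyl)oxy]methyl}cyclopent-1-ene-1-carbaldehyde | O=CC1=CC[C@H](OCc2ccc(OC)cc2)[C@]1(O)CO[Si](C(C)C)(C(C)C)C(C)C | intermediate
11 | (4S,5R)-4-[(4-methoxybenzyl)oxy]-5-[(triethylsilyl)oxy]-5-{[(triisopropylsilyl)oxy]methyl}cyclopent-1-ene-1-carbaldehyde | O=CC1=CC[C@H](OCc2ccc(OC)cc2)[C@]1(O[Si](CC)(CC)CC)CO[Si](C(C)C)(C(C)C)C(C)C | intermediate
12 | methyl acetate | CC(=O)OC | starting material
13 | methyl 2-[(1R,2S,3R,4S)-2-formyl-4-[(4-methoxybenzyl)oxy]-3-[(triethylsilyl)oxy]-3-{[(triisopropylsilyl)oxy]methyl}cyclopentyl]acetate | O=C[C@H]1[C@@H](CC(=O)OC)C[C@H](OCc2ccc(OC)cc2)[C@]1(O[Si](CC)(CC)CC)CO[Si](C(C)C)(C(C)C)C(C)C | intermediate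
14 | methyl 2-[(1R,2S,3R,4S)-2-(dimethoxymethyl)-4-[(4-methoxybenzyl)oxy]-3-[(triethylsilyl)oxy]-3-{[(triisopropylsilyl)oxy]methyl}cyclopentyl]acetate | COC(OC)[C@H]1[C@@H](CC(=O)OC)C[C@H](OCc2ccc(OC)cc2)[C@]1(O[Si](CC)(CC)CC)CO[Si](C(C)C)(C(C)C)C(C)C | intermediate
15 | methyl formate | COC=O | starting material
16 | methyl (2Z)-2-[(1S,2S,3R,4S)-2-(dimethoxymethyl)-4-[(4-methoxybenzyl)oxy]-3-[(triethylsilyl)oxy]-3-{[(triisopropylsilyl)oxy]methyl}cyclopentyl]-3-hydroxyprop-2-enoate | COC(OC)[C@H]1[C@@H](/C(=C/O)C(=O)OC)C[C@H](OCc2ccc(OC)cc2)[C@]1(O[Si](CC)(CC)CC)CO[Si](C(C)C)(C(C)C)C(C)C | intermediate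
17 | methyl (2Z)-2-[(1S,2S,3R,4S)-2-formyl-4-[(4-methoxybenzyl)oxy]-3-[(triethylsilyl)oxy]-3-{[(triisopropylsilyl)oxy]methyl}cyclopentyl]-3-hydroxyprop-2-enoate | O=C[C@H]1[C@@H](/C(=C/O)C(=O)OC)C[C@H](OCc2ccc(OC)cc2)[C@]1(O[Si](CC)(CC)CC)CO[Si](C(C)C)(C(C)C)C(C)C | intermediate
18 | methyl (1R,4aS,6S,7R,7aS)-1-hydroxy-6-[(4-methoxybenzyl)oxy]-7-[(triethylsilyl)oxy]-7-{[(triisopropylsilyl)oxy]methyl}-1,4a,5,6,7,7a-hexahydrocyclopenta[c]pyran-4-carboxylate | O[C@@H]1OC=C(C(=O)OC)[C@H]2C[C@H](OCc3ccc(OC)cc3)[C@](O[Si](CC)(CC)CC)(CO[Si](C(C)C)(C(C)C)C(C)C)[C@@H]12 | intermediate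
19 | methyl (1S,4aS,6S,7R,7aS)-6-[(4-methoxybenzyl)oxy]-1,7-bis[(triethylsilyl)oxy]-7-{[(triisopropylsilyl)oxy]methyl}-1,4a,5,6,7,7a-hexahydrocyclopenta[c]pyran-4-carboxylate | CC[Si](CC)(CC)O[C@@H]1OC=C(C(=O)OC)[C@H]2C[C@H](OCc3ccc(OC)cc3)[C@](O[Si](CC)(CC)CC)(CO[Si](C(C)C)(C(C)C)C(C)C)[C@@H]12 | intermediate
20 | methyl (1S,4aS,6S,7R,7aS)-6-hydroxy-1,7-bis[(triethylsilyl)oxy]-7-{[(triisopropylsilyl)oxy]methyl}-1,4a,5,6,7,7a-hexahydrocyclopenta[c]pyran-4-carboxylate | CC[Si](CC)(CC)O[C@@H]1OC=C(C(=O)OC)[C@H]2C[C@H](O)[C@](O[Si](CC)(CC)CC)(CO[Si](C(C)C)(C(C)C)C(C)C)[C@@H]12 | intermediate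
21 | (1S,4aS,6S,7R,7aS)-4-(hydroxymethyl)-1,7-bis[(triethylsilyl)oxy]-7-{[(triisopropylsilyl)oxy]methyl}-1,4a,5,6,7,7a-hexahydrocyclopenta[c]pyran-6-ol | CC[Si](CC)(CC)O[C@@H]1OC=C(CO)[C@H]2C[C@H](O)[C@](O[Si](CC)(CC)CC)(CO[Si](C(C)C)(C(C)C)C(C)C)[C@@H]12 | intermediate
22 | (1S,4aS,6S,7R,7aS)-4-{[(tert-butyldimethylsilyl)oxy]methyl}-1,7-bis[(triethylsilyl)oxy]-7-{[(triisopropylsilyl)oxy]methyl}-1,4a,5,6,7,7a-hexahydrocyclopenta[c]pyran-6-ol | CC[Si](CC)(CC)O[C@@H]1OC=C(CO[Si](C)(C)C(C)(C)C)[C@H]2C[C@H](O)[C@](O[Si](CC)(CC)CC)(CO[Si](C(C)C)(C(C)C)C(C)C)[C@@H]12 | intermediate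
23 | (diphenoxyphosphoryl)acetic acid | O=C(O)CP(=O)(Oc1ccccc1)Oc1ccccc1 | starting material
24 | (1S,4aS,6S,7R,7aS)-4-{[(tert-butyldimethylsilyl)oxy]methyl}-1,7-bis[(triethylsilyl)oxy]-7-{[(triisopropylsilyl)oxy]methyl}-1,4a,5,6,7,7a-hexahydrocyclopenta[c]pyran-6-yl 2-(diphenoxyphosphoryl)acetate | CC[Si](CC)(CC)O[C@@H]1OC=C(CO[Si](C)(C)C(C)(C)C)[C@H]2C[C@H](OC(=O)CP(=O)(Oc3ccccc3)Oc3ccccc3)[C@](O[Si](CC)(CC)CC)(CO[Si](C(C)C)(C(C)C)C(C)C)[C@@H]12 | intermediate
25 | 4-[(tert-butyldimethylsilyl)oxy]benzaldehyde | O=Cc1ccc(O[Si](C)(C)C(C)(C)C)cc1 | starting material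
26 | (1S,4aS,6S,7R,7aS)-4-{[(tert-butyldimethylsilyl)oxy]methyl}-1,7-bis[(triethylsilyl)oxy]-7-{[(triisopropylsilyl)oxy]methyl}-1,4a,5,6,7,7a-hexahydrocyclopenta[c]pyran-6-yl (2Z)-3-{4-[(tert-butyldimethylsilyl)oxy]phenyl}prop-2-enoate | CC[Si](CC)(CC)O[C@@H]1OC=C(CO[Si](C)(C)C(C)(C)C)[C@H]2C[C@H](OC(=O)/C=C\c3ccc(O[Si](C)(C)C(C)(C)C)cc3)[C@](O[Si](CC)(CC)CC)(CO[Si](C(C)C)(C(C)C)C(C)C)[C@@H]12 | intermediate
27 | (3R)-3-methylpentanoic acid | CC[C@@H](C)CC(=O)O | starting material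
28 | (1R,4aS,6S,7R,7aS)-4-{[(tert-butyldimethylsilyl)oxy]methyl}-1-hydroxy-7-[(triethylsilyl)oxy]-7-{[(triisopropylsilyl)oxy]methyl}-1,4a,5,6,7,7a-hexahydrocyclopenta[c]pyran-6-yl (2Z)-3-{4-[(tert-butyldimethylsilyl)oxy]phenyl}prop-2-enoate | O[C@@H]1OC=C(CO[Si](C)(C)C(C)(C)C)[C@H]2C[C@H](OC(=O)/C=C\c3ccc(O[Si](C)(C)C(C)(C)C)cc3)[C@](O[Si](CC)(CC)CC)(CO[Si](C(C)C)(C(C)C)C(C)C)[C@@H]12 | intermediate
29 | (1S,4aS,6S,7R,7aS)-4-{[(tert-butyldimethylsilyl)oxy]methyl}-1-{[(3R)-3-methylpentanoyl]oxy}-7-[(triethylsilyl)oxy]-7-{[(triisopropylsilyl)oxy]methyl}-1,4a,5,6,7,7a-hexahydrocyclopenta[c]pyran-6-yl (2Z)-3-{4-[(tert-butyldimethylsilyl)oxy]phenyl}prop-2-enoate | CC[C@@H](C)CC(=O)O[C@@H]1OC=C(CO[Si](C)(C)C(C)(C)C)[C@H]2C[C@H](OC(=O)/C=C\c3ccc(O[Si](C)(C)C(C)(C)C)cc3)[C@](O[Si](CC)(CC)CC)(CO[Si](C(C)C)(C(C)C)C(C)C)[C@@H]12 | intermediate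
30 | (1S,4aS,6S,7R,7aS)-7-hydroxy-4,7-bis(hydroxymethyl)-1-{[(3R)-3-methylpentanoyl]oxy}-1,4a,5,6,7,7a-hexahydrocyclopenta[c]pyran-6-yl (2Z)-3-(4-hydroxyphenyl)prop-2-enoate | CC[C@@H](C)CC(=O)O[C@@H]1OC=C(CO)[C@H]2C[C@H](OC(=O)/C=C\c3ccc(O)cc3)[C@](O)(CO)[C@@H]12 | target

**Step count and risks**
Total step count: 20. Longest linear sequence: 20 steps, from 1 to 30.

Steps most likely to fail:

Step 10. The enolate may add to the carbonyl carbon of the crowded aluminium complex instead of to C5, or the complex may form poorly next to the quaternary C8. A sequence that never uses the carbonyl as the electrophile sets out from 11 and comes back at 13: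
- Luche reduction (NaBH4, CeCl3·7H2O, MeOH, −40 °C) should give [(4S,5R)-4-(PMBO)-5-(TESO)-5-(TIPSOCH2)cyclopent-1-en-1-yl]methanol F1.
- Johnson–Claisen rearrangement (CH3C(OMe)3, propionic acid cat., toluene, 130 °C) moves the acetate unit onto C5 through a six-membered transition state, with the same steric bias for the face away from the C7 and C8 carbon/ether substituents, and should give methyl 2-[(1R,3R,4S)-2-methylidene-4-(PMBO)-3-(TESO)-3-(TIPSOCH2)cyclopentyl]acetate F2.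
- Hydroboration with 9-BBN and oxidation with NaBO3·4H2O puts hydrogen on C9 from the face away from the C5 side chain and should give methyl 2-[(1R,2R,3R,4S)-2-(hydroxymethyl)-4-(PMBO)-3-(TESO)-3-(TIPSOCH2)cyclopentyl]acetate F3.
- Dess–Martin oxidation of F3 returns the route to 13.

Step 19. The fluoride source may also cleave the aryl silyl ether, whose phenol would then be acylated, and the freed lactol may ring-open before it is esterified. The order of events is changed so that the aryl silyl ether is not yet present; the detour sets out from 24 and comes back at 29: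
- Buffered HF·pyridine on 24 should give (1R,4aS,6S,7R,7aS)-1-hydroxy-4-(TBSOCH2)-7-(TESO)-7-(TIPSOCH2)-1,4a,5,6,7,7a-hexahydrocyclopenta[c]pyran-6-yl 2-(diphenoxyphosphoryl)acetate F4.
- F4 is esterified at once with 27 (EDC·HCl, DMAP) to (1S,4aS,6S,7R,7aS)-1-{[(3R)-3-methylpentanoyl]oxy}-4-(TBSOCH2)-7-(TESO)-7-(TIPSOCH2)-1,4a,5,6,7,7a-hexahydrocyclopenta[c]pyran-6-yl 2-(diphenoxyphosphoryl)acetate F5.
- Olefination of F5 with 25 under the mild NaI/DBU variant of the Ando conditions (THF, 0 °C), which the acyl acetal should tolerate, returns the route to 29.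

Step 6. The alkenylmagnesium reagent carries its own acetal oxygens, which may disturb the chelate and erode facial selectivity, and the basic reagent may enolise the ketone. A smaller, non-coordinating nucleophile and a different ring closure are used instead; the detour sets out from 6 and comes back at 10:
- Chelation-controlled addition of HC≡CMgBr (MgBr2·OEt2, CH2Cl2/THF, −78 °C) should give (3R,4S)-4-(PMBO)-3-(TIPSOCH2)hept-6-en-1-yn-3-ol F6.
- Ring-closing enyne metathesis (second-generation Grubbs catalyst RuCl2(=CHPh)(PCy3)(H2IMes), ethene atmosphere, CH2Cl2, 40 °C) should give (1R,5S)-2-ethenyl-5-(PMBO)-1-(TIPSOCH2)cyclopent-2-en-1-ol F7.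
- Selective oxidative cleavage of the unhindered terminal vinyl group of F7 (OsO4 cat., NaIO4, 2,6-lutidine, dioxane/H2O) returns the route to enal 10.

**Further compounds**
F1 | step 10 | [(4S,5R)-4-(PMBO)-5-(TESO)-5-(TIPSOCH2)cyclopent-1-en-1-yl]methanol | OCC1=CC[C@H](OCc2ccc(OC)cc2)[C@]1(O[Si](CC)(CC)CC)CO[Si](C(C)C)(C(C)C)C(C)C
F2 | step 10 | methyl 2-[(1R,3R,4S)-2-methylidene-4-(PMBO)-3-(TESO)-3-(TIPSOCH2)cyclopentyl]acetate | C=C1[C@@H](CC(=O)OC)C[C@H](OCc2ccc(OC)cc2)[C@]1(O[Si](CC)(CC)CC)CO[Si](C(C)C)(C(C)C)C(C)C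
F3 | step 10 | methyl 2-[(1R,2R,3R,4S)-2-(hydroxymethyl)-4-(PMBO)-3-(TESO)-3-(TIPSOCH2)cyclopentyl]acetate | OC[C@H]1[C@@H](CC(=O)OC)C[C@H](OCc2ccc(OC)cc2)[C@]1(O[Si](CC)(CC)CC)CO[Si](C(C)C)(C(C)C)C(C)C
F4 | step 19 | (1R,4aS,6S,7R,7aS)-1-hydroxy-4-(TBSOCH2)-7-(TESO)-7-(TIPSOCH2)-1,4a,5,6,7,7a-hexahydrocyclopenta[c]pyran-6-yl 2-(diphenoxyphosphoryl)acetate | O[C@@H]1OC=C(CO[Si](C)(C)C(C)(C)C)[C@H]2C[C@H](OC(=O)CP(=O)(Oc3ccccc3)Oc3ccccc3)[C@](O[Si](CC)(CC)CC)(CO[Si](C(C)C)(C(C)C)C(C)C)[C@@H]12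
F5 | step 19 | (1S,4aS,6S,7R,7aS)-1-{[(3R)-3-methylpentanoyl]oxy}-4-(TBSOCH2)-7-(TESO)-7-(TIPSOCH2)-1,4a,5,6,7,7a-hexahydrocyclopenta[c]pyran-6-yl 2-(diphenoxyphosphoryl)acetate | CC[C@@H](C)CC(=O)O[C@@H]1OC=C(CO[Si](C)(C)C(C)(C)C)[C@H]2C[C@H](OC(=O)CP(=O)(Oc3ccccc3)Oc3ccccc3)[C@](O[Si](CC)(CC)CC)(CO[Si](C(C)C)(C(C)C)C(C)C)[C@@H]12
F6 | step 6 | (3R,4S)-4-(PMBO)-3-(TIPSOCH2)hept-6-en-1-yn-3-ol | C=CC[C@H](OCc1ccc(OC)cc1)[C@](O)(CO[Si](C(C)C)(C(C)C)C(C)C)C#C
F7 | step 6 | (1R,5S)-2-ethenyl-5-(PMBO)-1-(TIPSOCH2)cyclopent-2-en-1-ol | C=CC1=CC[C@H](OCc2ccc(OC)cc2)[C@]1(O)CO[Si](C(C)C)(C(C)C)C(C)C
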